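**Retrosynthetic overview**

1. Locants (decalin numbering): ring B = C1–C4, C4a, C8a; ring A = C4a, C5–C8, C8a. C1 bears CH3 and the quinonylmethyl group, C2 a CH3, C4a the angular CH3, C5 the propanoic acid chain, C6 the isopropylidene.
2. Endgame: the quinone comes from a 2,5-dimethoxy-3-methylbenzyl unit by oxidation, the CO2H from a nitrile, and the C2 methyl from a C2–CH2SO2Ph arm.
3. Key disconnection C1–C2 (closes ring B): 6-exo-trig cyclisation of the tertiary C1 radical, released from a temporary C1 carboxyl (lost as CO2), onto an E-vinyl sulfone tethered through C4a. Enabling feature: C1 is a hydrogen-free, fully substituted carbon lying 1,6 to the exocyclic carbon on C2, so C1 can be a tertiary radical and the future C2 methyl can carry the temporary sulfonyl group.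
4. Ring A precursor: C8a by Johnson–Claisen chirality transfer from (1R)-2-methylcyclohex-2-en-1-ol (this step also brings in the carboxyl-bearing C1); C4a by anti cuprate addition to the derived enone; C5 by Michael addition and equilibration; C6=CMe2 by selenium-based olefination; aryl unit by enolate benzylation.
5. Ring order: ring A (carried from 2-methylcyclohex-2-enone) → ring B (key step) → quinone ring unveiled last.

Key step: step 16

Remark: 2,2-bis(methylselanyl)propane (the selenoketal of acetone, step 11) is treated as a stock reagent; it is the one-step condensation product of acetone and methaneselenol.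

**Route**

Step 1
Reactants: 1 4-methoxy-2-methylphenol
Product: 2 2-hydroxy-5-methoxy-3-methylbenzaldehyde
Conditions: (CH2O)n, MgCl2, Et3N, MeCN, reflux
Reagents that add atoms: paraformaldehyde (as formaldehyde), C=O
Why: Casnati–Skattebøl ortho-formylation, in which the magnesium phenoxide directs formylation to the single free ortho position and the aldehyde oxidation level is reached by hydride transfer to a second formaldehyde.

Step 2
Reactants: 2 2-hydroxy-5-methoxy-3-methylbenzaldehyde
Product: 3 2,5-dimethoxy-3-methylbenzaldehyde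
Conditions: MeI, K2CO3, DMF, 40 °C
Reagents that add atoms: iodomethane, CI
Why: Williamson O-methylation of the phenoxide, to which the aldehyde is inert.

Step 3
Reactants: 3 2,5-dimethoxy-3-methylbenzaldehyde
Product: 4 (2,5-dimethoxy-3-methylphenyl)methanol
Conditions: NaBH4, MeOH, 0 °C
Reagents that add atoms: none
Why: Borohydride reduction of the aldehyde to the benzylic alcohol.

Step 4
Reactants: 4 (2,5-dimethoxy-3-methylphenyl)methanol
Product: 5 1-(bromomethyl)-2,5-dimethoxy-3-methylbenzene
Conditions: PBr3, Et2O, 0 °C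
Reagents that add atoms: phosphorus tribromide, BrP(Br)Br
Why: Alcohol-to-bromide substitution with PBr3 (SN2 on the phosphite ester), which is clean at a primary benzylic carbon; the bromide should be used directly.

Step 5
Reactants: 6 2-methylcyclohex-2-en-1-one
Product: 7 (1R)-2-methylcyclohex-2-en-1-ol
Conditions: (S)-2-methyl-CBS-oxazaborolidine (10 mol %), BH3·SMe2, THF, −20 °C; MeOH quench
Reagents that add atoms: none
Why: Corey–Bakshi–Shibata reduction, in which the methyl-substituted alkenyl arm acts as the large group so that the (S)-catalyst should deliver hydride to the face giving the (1R)-carbinol, the stereocentre from which all others are relayed.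

Step 6
Reactants: 7 (1R)-2-methylcyclohex-2-en-1-ol; 8 trimethyl orthopropionate
Product: 10 methyl 2-[(1R)-2-methylcyclohex-2-en-1-yl]propanoate (2RS in the chain), via ketene acetal 9 (not isolated)
Conditions: EtCO2H (cat.), xylene, 140 °C, MeOH distilled off
Reagents that add atoms: none
Why: Johnson–Claisen rearrangement, in which ketene acetal 9 undergoes a suprafacial [3,3] shift that transfers the C–O stereocentre to the new C–C bond at the ring carbon that becomes C8a, on the same face, and moves the alkene to the methyl-bearing carbon; the chain CH(CH3) centre forms as a mixture that does not matter.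

Step 7
Reactants: 10 methyl 2-[(1R)-2-methylcyclohex-2-en-1-yl]propanoate
Product: 11 methyl 2-[(1R)-2-methyl-4-oxocyclohex-2-en-1-yl]propanoate (2RS in the chain)
Conditions: Mn(OAc)3·2H2O (10 mol %), t-BuOOH (in decane), 3 Å molecular sieves, EtOAc, rt
Reagents that add atoms: tert-butyl hydroperoxide, CC(C)(C)OO
Why: Manganese-catalysed allylic oxidation with t-BuOOH, which should attack the only unhindered allylic methylene and give the conjugated 3-methyl-4-substituted cyclohexenone without touching the ring stereocentre.

Step 8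
Reactants: 11 methyl 2-[(1R)-2-methyl-4-oxocyclohex-2-en-1-yl]propanoate; 12 but-3-en-1-ylmagnesium bromide
Product: 13 methyl 2-[(1R,2R)-2-(but-3-en-1-yl)-2-methyl-4-(trimethylsilyloxy)cyclohex-3-en-1-yl]propanoate (2RS in the chain)
Conditions: CuBr·SMe2 (10 mol %), Me3SiCl, HMPA, THF, −78 °C; Et3N, pentane work-up
Reagents that add atoms: chlorotrimethylsilane, C[Si](C)(C)Cl
Why: Me3SiCl-accelerated copper-catalysed conjugate addition, in which the side chain on the γ-carbon sits pseudoaxial next to the vinylic methyl (A1,2 strain) and the butenyl group enters the β-carbon anti to it, setting the quaternary centre (C4a) trans to the side chain, while silylation fixes the enolate regiochemistry.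

Step 9
Reactants: 13 methyl 2-[(1R,2R)-2-(but-3-en-1-yl)-2-methyl-4-(trimethylsilyloxy)cyclohex-3-en-1-yl]propanoate; 5 1-(bromomethyl)-2,5-dimethoxy-3-methylbenzene
Product: 14 methyl 2-[(1S,2R)-2-(but-3-en-1-yl)-2-methyl-4-(trimethylsilyloxy)cyclohex-3-en-1-yl]-3-(2,5-dimethoxy-3-methylphenyl)-2-methylpropanoate (mixture at C2 of the chain)
Conditions: LiN(i-Pr)2, THF, −78 °C; then 5, DMPU, −78 → −20 °C
Reagents that add atoms: none
Why: Ester enolate alkylation (SN2 on the benzylic bromide), in which the amide base removes the only acidic C–H without attacking the silyl enol ether and benzylation builds the fully substituted carbon that becomes C1; its configuration is of no consequence because it is later a planar radical.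

Step 10
Reactants: 14 methyl 2-[(1S,2R)-2-(but-3-en-1-yl)-2-methyl-4-(trimethylsilyloxy)cyclohex-3-en-1-yl]-3-(2,5-dimethoxy-3-methylphenyl)-2-methylpropanoate; 15 acrylonitrile
Product: 16 methyl 2-[(1S,2R,3S)-2-(but-3-en-1-yl)-3-(2-cyanoethyl)-2-methyl-4-oxocyclohexyl]-3-(2,5-dimethoxy-3-methylphenyl)-2-methylpropanoate
Conditions: [(Me2N)3S][Me3SiF2] (10 mol %), THF, −78 → 0 °C; aq NH4Cl; then NaOMe (cat.), MeOH, 0 °C → rt
Reagents that add atoms: none
Why: Fluoride-catalysed Michael addition of the enol silane to acrylonitrile forms the C–C bond at the regiodefined α-carbon, and methoxide equilibration of this enolisable centre should favour the isomer with the cyanoethyl chain equatorial, cis to the ring methyl and trans to the butenyl arm, as needed at C5.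

Step 11
Reactants: 16 methyl 2-[(1S,2R,3S)-2-(but-3-en-1-yl)-3-(2-cyanoethyl)-2-methyl-4-oxocyclohexyl]-3-(2,5-dimethoxy-3-methylphenyl)-2-methylpropanoate
Product: 17 methyl 2-[(1S,2R,3S)-2-(but-3-en-1-yl)-3-(2-cyanoethyl)-4-hydroxy-2-methyl-4-[2-(methylselanyl)propan-2-yl]cyclohexyl]-3-(2,5-dimethoxy-3-methylphenyl)-2-methylpropanoate (either carbinol epimer)
Conditions: Me2C(SeMe)2, n-BuLi, THF, −78 °C; then 16, −78 °C; aq NH4Cl
Reagents that add atoms: 2,2-bis(methylselanyl)propane, CC(C)([Se]C)[Se]C
Why: Addition of the α-selenoalkyllithium made by Se/Li exchange (first stage of a selenium-based olefination), a reagent that is strongly nucleophilic but weakly basic and should therefore add to the hindered, enolisable ketone rather than to the ester or nitrile; the new carbinol centre is lost in the next step.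

Step 12
Reactants: 17 the β-hydroxy selenide of step 11
Product: 18 methyl 2-[(1S,2S,3S)-2-(but-3-en-1-yl)-3-(2-cyanoethyl)-2-methyl-4-(propan-2-ylidene)cyclohexyl]-3-(2,5-dimethoxy-3-methylphenyl)-2-methylpropanoate
Conditions: SOCl2, Et3N, CH2Cl2, 0 °C → rt
Reagents that add atoms: none
Why: Reductive elimination of the β-hydroxy selenide (chlorosulfite formation, then anti loss of the selenium and oxygen groups) gives the tetrasubstituted isopropylidene alkene regiospecifically, which a dehydration could not, and it locks the adjacent ring stereocentre.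

Step 13
Reactants: 18 the methyl ester of step 12
Product: 19 2-[(1S,2S,3S)-2-(but-3-en-1-yl)-3-(2-cyanoethyl)-2-methyl-4-(propan-2-ylidene)cyclohexyl]-3-(2,5-dimethoxy-3-methylphenyl)-2-methylpropanoic acid
Conditions: LiI, pyridine, reflux; then 1 M HCl
Reagents that add atoms: none
Why: SN2 O-demethylation by iodide, which attacks the methyl carbon and so cleaves the neopentyl quaternary ester that resists saponification, while nitrile, alkenes and aryl ethers stay intact.

Step 14
Reactants: 19 the acid of step 13; 20 phenyl vinyl sulfone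
Product: 21 2-[(1S,2S,3S)-3-(2-cyanoethyl)-2-methyl-2-[(3E)-4-(phenylsulfonyl)but-3-en-1-yl]-4-(propan-2-ylidene)cyclohexyl]-3-(2,5-dimethoxy-3-methylphenyl)-2-methylpropanoic acid
Conditions: second-generation Grubbs catalyst (5 mol %), CH2Cl2, 40 °C
Reagents that add atoms: none
Why: Olefin cross-metathesis of the unhindered terminal alkene with the electron-poor vinyl sulfone should give the E-vinyl sulfone, the tetrasubstituted isopropylidene being inert to the ruthenium carbene.

Step 15
Reactants: 21 the vinyl sulfone acid of step 14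
Product: 22 1,3-dioxoisoindolin-2-yl 2-[(1S,2S,3S)-3-(2-cyanoethyl)-2-methyl-2-[(3E)-4-(phenylsulfonyl)but-3-en-1-yl]-4-(propan-2-ylidene)cyclohexyl]-3-(2,5-dimethoxy-3-methylphenyl)-2-methylpropanoate
Conditions: N-hydroxyphthalimide, i-PrN=C=N-i-Pr, DMAP (cat.), CH2Cl2, rt
Reagents that add atoms: N-hydroxyphthalimide, O=C1c2ccccc2C(=O)N1O
Why: Carbodiimide esterification with N-hydroxyphthalimide converts the tertiary acid into a redox-active ester, the latent source of the C1 radical.

Step 16
Reactants: 22 the N-acyloxyphthalimide of step 15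
Product: 23 3-[(1R,2R,4aR,5S,8aS)-1-[(2,5-dimethoxy-3-methylphenyl)methyl]-1,4a-dimethyl-2-[(phenylsulfonyl)methyl]-6-(propan-2-ylidene)decahydronaphthalen-5-yl]propanenitrile
Conditions: Ru(bpy)3(PF6)2 (2 mol %), Hantzsch ester (diethyl 1,4-dihydro-2,6-dimethylpyridine-3,5-dicarboxylate), CH2Cl2 (0.01 M), blue LEDs, rt
Reagents that add atoms: none
Why: The photoreduced ruthenium complex transfers an electron to the N-acyloxyphthalimide, which fragments to phthalimide anion, CO2 and the tertiary C1 radical; this nucleophilic radical adds to the β-carbon (C2) of the E-vinyl sulfone held on C4a, and the α-sulfonyl radical takes a hydrogen atom from the Hantzsch ester. The closest known reaction type is the visible-light decarboxylative conjugate addition of tertiary radicals from N-acyloxyphthalimides to electron-poor alkenes, which builds quaternary carbons, combined with classical 6-exo radical Michael cyclisation. Ring B closes 6-exo-trig through a chair transition state trans-fused to ring A, because the radical carbon and the tether are both equatorial on the pre-set C8a and C4a centres. C2 is controlled by this chair, the sulfonylmethyl arm of the E-alkene going equatorial; C1 is controlled by the angular C4a methyl, which should force the smaller methyl of the planar radical axial (syn to it) and the arylmethyl group equatorial, giving the spatial arrangement of the target (the descriptors of 23 differ only because sulfur changes the priorities). The step needs cyclisation to outrun hydrogen transfer to the uncyclised radical, which the strongly electrophilic acceptor, high dilution and the slow donor should secure, and it needs the facial preference at C1, which rests on the 1,3-diaxial penalty between the C4a methyl and an axial arylmethyl group.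

Step 17
Reactants: 23 the cyclised sulfone of step 16
Product: 24 3-[(1S,2R,4aR,5S,8aR)-1-[(2,5-dimethoxy-3-methylphenyl)methyl]-1,2,4a-trimethyl-6-(propan-2-ylidene)decahydronaphthalen-5-yl]propanenitrile
Conditions: Na/Hg (6 % Na), Na2HPO4, MeOH–THF, −20 °C
Reagents that add atoms: none
Why: Reductive desulfonylation with sodium amalgam (electron transfer, C–S cleavage, protonation) turns the CH2SO2Ph arm into the C2 methyl group without touching the stereocentres.

Step 18
Reactants: 24 the nitrile of step 17
Product: 26 3-[(1S,2R,4aR,5S,8aR)-1-[(2,5-dimethoxy-3-methylphenyl)methyl]-1,2,4a-trimethyl-6-(propan-2-ylidene)decahydronaphthalen-5-yl]propanoic acid, via primary amide 25 (not isolated)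
Conditions: KOH, H2O–HOCH2CH2OH, 130 °C; then 1 M HCl
Reagents that add atoms: potassium hydroxide, [K+].[OH-]; water, O
Why: Alkaline nitrile hydrolysis through amide 25, which is safe because no stereocentre is α to the nitrile and the aryl methyl ethers and the tetrasubstituted alkene are stable to hydroxide.

Step 19
Reactants: 26 the acid of step 18
Product: 27 3-[(1S,2R,4aR,5S,8aR)-1,2,4a-trimethyl-1-[(5-methyl-3,6-dioxocyclohexa-1,4-dien-1-yl)methyl]-6-(propan-2-ylidene)decahydronaphthalen-5-yl]propanoic acid
Conditions: (NH4)2Ce(NO3)6, MeCN–H2O, 0 °C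
Reagents that add atoms: water, O
Why: Oxidative demethylation of the hydroquinone dimethyl ether to the para-quinone (water supplies the two carbonyl oxygens) should be faster than any oxidation of the tetrasubstituted alkene or the acid.

**Compound list**

1 | 4-methoxy-2-methylphenol | COc1ccc(O)c(C)c1 | starting material
2 | 2-hydroxy-5-methoxy-3-methylbenzaldehyde | COc1cc(C)c(O)c(C=O)c1 | intermediate
3 | 2,5-dimethoxy-3-methylbenzaldehyde | COc1cc(C)c(OC)c(C=O)c1 | intermediate
4 | (2,5-dimethoxy-3-methylphenyl)methanol | COc1cc(C)c(OC)c(CO)c1 | intermediate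
5 | 1-(bromomethyl)-2,5-dimethoxy-3-methylbenzene | COc1cc(C)c(OC)c(CBr)c1 | intermediate
6 | 2-methylcyclohex-2-en-1-one | CC1=CCCCC1=O | starting material
7 | (1R)-2-methylcyclohex-2-en-1-ol | CC1=CCCC[C@H]1O | intermediate
8 | trimethyl orthopropionate (1,1,1-trimethoxypropane) | CCC(OC)(OC)OC | starting material
9 | 1-methoxy-1-{[(1R)-2-methylcyclohex-2-en-1-yl]oxy}prop-1-ene (ketene acetal, not isolated) | CC=C(OC)O[C@@H]1CCCC=C1C | intermediate
10 | methyl 2-[(1R)-2-methylcyclohex-2-en-1-yl]propanoate (2RS in the chain) | COC(=O)C(C)[C@H]1CCCC=C1C | intermediate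
11 | methyl 2-[(1R)-2-methyl-4-oxocyclohex-2-en-1-yl]propanoate (2RS in the chain) | COC(=O)C(C)[C@H]1CCC(=O)C=C1C | intermediate
12 | but-3-en-1-ylmagnesium bromide | C=CCC[Mg]Br | starting material
13 | methyl 2-[(1R,2R)-2-(but-3-en-1-yl)-2-methyl-4-(trimethylsilyloxy)cyclohex-3-en-1-yl]propanoate (2RS in the chain) | COC(=O)C(C)[C@H]3CCC(O[Si](C)(C)C)=C[C@]3(C)CCC=C | intermediate
14 | methyl 2-[(1S,2R)-2-(but-3-en-1-yl)-2-methyl-4-(trimethylsilyloxy)cyclohex-3-en-1-yl]-3-(2,5-dimethoxy-3-methylphenyl)-2-methylpropanoate (mixture at C2 of the chain) | COC(=O)C(C)(Cc1cc(OC)cc(C)c1OC)[C@H]3CCC(O[Si](C)(C)C)=C[C@]3(C)CCC=C | intermediate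
15 | acrylonitrile | C=CC#N | starting material
16 | methyl 2-[(1S,2R,3S)-2-(but-3-en-1-yl)-3-(2-cyanoethyl)-2-methyl-4-oxocyclohexyl]-3-(2,5-dimethoxy-3-methylphenyl)-2-methylpropanoate | COC(=O)C(C)(Cc1cc(OC)cc(C)c1OC)[C@H]3CCC(=O)[C@@H](CCC#N)[C@]3(C)CCC=C | intermediate
17 | methyl 2-[(1S,2R,3S)-2-(but-3-en-1-yl)-3-(2-cyanoethyl)-4-hydroxy-2-methyl-4-[2-(methylselanyl)propan-2-yl]cyclohexyl]-3-(2,5-dimethoxy-3-methylphenyl)-2-methylpropanoate (either carbinol epimer) | COC(=O)C(C)(Cc1cc(OC)cc(C)c1OC)[C@H]3CCC(O)(C(C)(C)[Se]C)[C@@H](CCC#N)[C@]3(C)CCC=C | intermediate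
18 | methyl 2-[(1S,2S,3S)-2-(but-3-en-1-yl)-3-(2-cyanoethyl)-2-methyl-4-(propan-2-ylidene)cyclohexyl]-3-(2,5-dimethoxy-3-methylphenyl)-2-methylpropanoate | COC(=O)C(C)(Cc1cc(OC)cc(C)c1OC)[C@H]3CCC(=C(C)C)[C@@H](CCC#N)[C@]3(C)CCC=C | intermediate
19 | 2-[(1S,2S,3S)-2-(but-3-en-1-yl)-3-(2-cyanoethyl)-2-methyl-4-(propan-2-ylidene)cyclohexyl]-3-(2,5-dimethoxy-3-methylphenyl)-2-methylpropanoic acid | OC(=O)C(C)(Cc1cc(OC)cc(C)c1OC)[C@H]3CCC(=C(C)C)[C@@H](CCC#N)[C@]3(C)CCC=C | intermediate
20 | phenyl vinyl sulfone | C=CS(=O)(=O)c1ccccc1 | starting material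
21 | 2-[(1S,2S,3S)-3-(2-cyanoethyl)-2-methyl-2-[(3E)-4-(phenylsulfonyl)but-3-en-1-yl]-4-(propan-2-ylidene)cyclohexyl]-3-(2,5-dimethoxy-3-methylphenyl)-2-methylpropanoic acid | OC(=O)C(C)(Cc1cc(OC)cc(C)c1OC)[C@H]3CCC(=C(C)C)[C@@H](CCC#N)[C@]3(C)CC/C=C/S(=O)(=O)c2ccccc2 | intermediate
22 | 1,3-dioxoisoindolin-2-yl ester of 21 | O=C(ON1C(=O)c2ccccc2C1=O)C(C)(Cc1cc(OC)cc(C)c1OC)[C@H]3CCC(=C(C)C)[C@@H](CCC#N)[C@]3(C)CC/C=C/S(=O)(=O)c2ccccc2 | intermediate
23 | 3-[(1R,2R,4aR,5S,8aS)-1-[(2,5-dimethoxy-3-methylphenyl)methyl]-1,4a-dimethyl-2-[(phenylsulfonyl)methyl]-6-(propan-2-ylidene)decahydronaphthalen-5-yl]propanenitrile | COc1cc(C)c(OC)c(C[C@]2(C)[C@H]3CCC(=C(C)C)[C@@H](CCC#N)[C@]3(C)CC[C@H]2CS(=O)(=O)c4ccccc4)c1 | intermediate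
24 | 3-[(1S,2R,4aR,5S,8aR)-1-[(2,5-dimethoxy-3-methylphenyl)methyl]-1,2,4a-trimethyl-6-(propan-2-ylidene)decahydronaphthalen-5-yl]propanenitrile | COc1cc(C)c(OC)c(C[C@]2(C)[C@H]3CCC(=C(C)C)[C@@H](CCC#N)[C@]3(C)CC[C@H]2C)c1 | intermediate
25 | 3-[(1S,2R,4aR,5S,8aR)-1-[(2,5-dimethoxy-3-methylphenyl)methyl]-1,2,4a-trimethyl-6-(propan-2-ylidene)decahydronaphthalen-5-yl]propanamide (not isolated) | COc1cc(C)c(OC)c(C[C@]2(C)[C@H]3CCC(=C(C)C)[C@@H](CCC(N)=O)[C@]3(C)CC[C@H]2C)c1 | intermediate
26 | 3-[(1S,2R,4aR,5S,8aR)-1-[(2,5-dimethoxy-3-methylphenyl)methyl]-1,2,4a-trimethyl-6-(propan-2-ylidene)decahydronaphthalen-5-yl]propanoic acid | COc1cc(C)c(OC)c(C[C@]2(C)[C@H]3CCC(=C(C)C)[C@@H](CCC(=O)O)[C@]3(C)CC[C@H]2C)c1 | intermediate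
27 | 3-[(1S,2R,4aR,5S,8aR)-1,2,4a-trimethyl-1-[(5-methyl-3,6-dioxocyclohexa-1,4-dien-1-yl)methyl]-6-(propan-2-ylidene)decahydronaphthalen-5-yl]propanoic acid | CC1=CC(=O)C=C(C[C@]2(C)[C@H]3CCC(=C(C)C)[C@@H](CCC(=O)O)[C@]3(C)CC[C@H]2C)C1=O | target

**Step count and risks**

Total step count: 19. Longest linear sequence: 15 steps (steps 5–19 from 2-methylcyclohex-2-en-1-one; the aryl branch, steps 1–4 then 9–19, is equally long).

Steps most likely to fail:

1. Step 16. The tertiary radical may be quenched by hydrogen transfer, or lose a β-hydrogen, before it cyclises, and closure through the alternative chair would erode the configuration at C1. Fallback: from acid 21, coupling with PhSeH (N,N′-dicyclohexylcarbodiimide, DMAP) would give the Se-phenyl selenoester F1. Slow syringe-pump addition of (Me3Si)3SiH and AIBN in benzene at 80 °C generates the acyl radical, which loses CO to the same C1 radical in a chain process where the donor concentration can be set as low as needed. The cyclised sulfone rejoins the route at 23.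

2. Step 10. The fluoride-generated enolate may lose its regiochemical integrity by proton transfer, the acceptor may oligomerise, and equilibration may leave a large share of the wrong epimer at the chain-bearing carbon. Fallback: from enol silane 14, an amine-salt (iminium) catalysed Mukaiyama–Michael addition to acrolein activates the acceptor instead of the donor and should give the keto aldehyde F2. I2 in aqueous NH3/THF converts the aldehyde into the nitrile, and the same NaOMe equilibration rejoins the route at 16.

3. Step 11. The bulky tertiary carbanion may enolise the hindered ketone instead of adding, so that the olefination stalls. Fallback: from ketone 16, mixed McMurry coupling with excess acetone (TiCl4, Zn, pyridine, THF, reflux; low-valent titanium) makes the isopropylidene group in one operation and rejoins the route at 18, replacing steps 11 and 12; it makes no new compound (F0).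

Further compounds
F1 | step 16 | Se-phenyl 2-[(1S,2S,3S)-3-(2-cyanoethyl)-2-methyl-2-[(3E)-4-(phenylsulfonyl)but-3-en-1-yl]-4-(propan-2-ylidene)cyclohexyl]-3-(2,5-dimethoxy-3-methylphenyl)-2-methylpropaneselenoate | O=C([Se]c1ccccc1)C(C)(Cc1cc(OC)cc(C)c1OC)[C@H]3CCC(=C(C)C)[C@@H](CCC#N)[C@]3(C)CC/C=C/S(=O)(=O)c2ccccc2
F2 | step 10 | methyl 2-[(1S,2R,3S)-2-(but-3-en-1-yl)-2-methyl-4-oxo-3-(3-oxopropyl)cyclohexyl]-3-(2,5-dimethoxy-3-methylphenyl)-2-methylpropanoate | COC(=O)C(C)(Cc1cc(OC)cc(C)c1OC)[C@H]3CCC(=O)[C@@H](CCC=O)[C@]3(C)CCC=C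
F0 | step 11 | none | none
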